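**Plan**

1. Numbering: ring A = C1–C5 and C10 (C3 carbinol, C4 gem-dimethyl), ring B = C5–C10 (C10 angular methyl), C11 = CH2O on C9, C12 = exocyclic CH2 on C8. Retrosynthetic cuts, in order: C8=C12 (methylenation of a C8 ketone), C11–O (oxa-Michael), C9–C11 (Mannich methylenation), C4–C5 (epoxide-initiated closure of ring A), then C7–C8 and C5–C6 together (the C6=C7 unit is excised as an alkyne), and last the two cyclobutanone bonds of a ketene [2+2].
2. Enabling feature: C8, C9, C10 and C5 can be held as a cyclobutanone with C8 as the carbonyl carbon. Its strained C8–C5 bond (roughly 26 kcal/mol of ring strain, next to C=O) is opened on zerovalent nickel and an alkyne is stitched in as C6=C7. This gives the C8 enone, whose gamma carbon (C5), alpha' carbon (C9) and carbonyl (C8) are exactly the three sites still to be substituted.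
3. Forward order: acyclic diene 1 + dichloroketene → cyclobutanone 5 → ring B by alkyne insertion (7) → desilylation and Shi epoxidation → ring A by cyclization of the epoxide onto C5 of the silyl dienol ether → C11, then the coumarin, then C12.
4. Stereochemistry: C10 by ligand-controlled cleavage of one of the two enantiotopic ring bonds in the key step; C3 by Shi epoxidation (reagent control); C5 by equilibration of the ring fusion to trans through the extended enolate; C9 by protonation of the enolate after the oxa-Michael addition (CH2OAr equatorial).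
5. Because C3 is set independently by reagent control, any leakage at C10 becomes a diastereomer of the decalin and should be removable at compound 13.

Key step: step 3

**Route**

Step 1
Reactants: 1 2,6-dimethylhepta-1,5-diene; 2 trichloroacetyl chloride
Product: 4 (±)-2,2-dichloro-3-methyl-3-(4-methylpent-3-en-1-yl)cyclobutan-1-one, via dichloroketene 3 (not isolated)
Conditions: Zn(Cu), POCl3, Et2O, 0 °C to rt, 2 added slowly to 1 (1.5 equiv)
Reagents that add atoms: none
Why: Ketene–alkene [2+2] cycloaddition in which the ketene carbonyl carbon should bond to the unhindered CH2 terminus and the CCl2 carbon to the tertiary carbon, the 1,1-disubstituted alkene reacting in preference to the more hindered trisubstituted one (the stereocentre of racemic 4 disappears in step 2).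

Step 2
Reactants: 4
Product: 5 3-methyl-3-(4-methylpent-3-en-1-yl)cyclobutan-1-one
Conditions: Zn dust, AcOH, rt to 50 °C
Reagents that add atoms: none
Why: Reductive dechlorination of an alpha,alpha-dichloroketone by zinc, the standard second half of the dichloroketene route to cyclobutanones, should leave the isolated alkene untouched and give a prochiral ketone whose two C(O)–CH2 bonds are enantiotopic.

Step 3
Reactants: 5; 6 ethynyltrimethylsilane
Product: 7 (S)-5-methyl-5-(4-methylpent-3-en-1-yl)-3-(trimethylsilyl)cyclohex-2-en-1-one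
Conditions: Ni(cod)2 (10 mol %), chiral monodentate phosphoramidite ligand (20 mol %, antipode chosen to give (S)-7), toluene, 80 °C, 6 by syringe pump
Reagents that add atoms: none
Why: Proposed new method: oxidative cyclization of the strained C=O of 5 and the alkyne on zerovalent nickel should give a spiro oxanickelacyclopentene, beta-carbon elimination then opens the four-membered ring with release of its strain, and C(sp3)–C(sp2) reductive elimination closes the cyclohexenone, so that C8 gains its bond to C7 and the migrating ring CH2 (C5) its bond to C6 in one catalytic event. The closest known reaction type is the nickel-catalysed intermolecular insertion of alkynes into 3,3-disubstituted cyclobutanones with achiral phosphines, and ligand-controlled choice between enantiotopic ring bonds is known for intramolecular nickel- and rhodium-catalysed cyclobutanone openings; the new element is their combination. Ring B is closed as a formal [4+2] two-carbon ring expansion (four- to six-membered ring through a seven-membered nickelacycle), not by cyclization of a chain. The quaternary C10 becomes stereogenic because only one of the two enantiotopic C(O)–CH2 bonds is cut, and the chiral ligand on nickel is the controlling element. The step needs this enantiotopic-bond selectivity (the uncertain point, since methyl and the alkyl chain on C10 differ only modestly), chemoselectivity for the ketone over the remote alkene (secured by ring strain) and suppression of alkyne oligomerization (bulky silyl group, slow addition). There is no regiochemical issue at the ketone because C9 is left unsubstituted until step 9, and silicon is drawn on C6 although either sense of alkyne insertion would converge on 8 in step 4.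

Step 4
Reactants: 7
Product: 8 (R)-5-methyl-5-(4-methylpent-3-en-1-yl)cyclohex-2-en-1-one
Conditions: TBAF·3H2O, THF–DMSO, 60 °C
Reagents that add atoms: none
Why: Fluoride-induced protodesilylation of an alkenylsilane, eased here because silicon sits on the electron-poor beta carbon of an enone, should remove the group that made the alkyne manageable without touching C10.

Step 5
Reactants: 8
Product: 9 (R)-5-{2-[(R)-3,3-dimethyloxiran-2-yl]ethyl}-5-methylcyclohex-2-en-1-one
Conditions: D-fructose-derived ketone catalyst (30 mol %), Oxone (2KHSO5·KHSO4·K2SO4), K2CO3, Bu4NHSO4, MeCN–CH2(OMe)2/aq. buffer pH 10.5, 0 °C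
Reagents that add atoms: potassium peroxymonosulfate [K+].[O-]S(=O)(=O)OO
Why: Shi epoxidation, in which the chiral dioxirane should attack the electron-rich trisubstituted alkene and not the enone and, through the spiro transition state, give the (R)-epoxide whose CH carbon becomes C3.

Step 6
Reactants: 9
Product: 11 tert-butyl({(S)-5-[2-((R)-3,3-dimethyloxiran-2-yl)ethyl]-5-methylcyclohexa-1,3-dien-1-yl}oxy)dimethylsilane, via potassium dienolate 10 (not isolated)
Conditions: KN(SiMe3)2 (0.95 equiv), THF, −78 to 0 °C; then TBSCl, −78 °C to rt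
Reagents that add atoms: tert-butyldimethylsilyl chloride CC(C)(C)[Si](C)(C)Cl
Why: With a slight deficit of base the kinetic alpha' enolate should equilibrate through the remaining ketone to the more delocalized extended (gamma-deprotonated) dienolate, whose O-silylation gives the linear dienol ether needed for attack through C5 (the cross-conjugated isomer would react at C9 and must be avoided).

Step 7
Reactants: 11
Product: 12 (4aR,6R,8aS)-6-hydroxy-5,5,8a-trimethyl-4a,5,6,7,8,8a-hexahydronaphthalen-2(1H)-one
Conditions: MeAlCl2 (1.2 equiv), CH2Cl2, −78 °C; aq. HCl work-up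
Reagents that add atoms: none
Why: Proposed new method: the Lewis acid should open the trisubstituted epoxide at its tertiary carbon (C4), and the cation-like centre should be captured 6-exo by C5, the gamma terminus of the silyl dienol ether (attack through C7 would need a bridged eight-membered ring), regenerating the C8 enone after loss of silicon; the closest known reaction types are epoxide-initiated cation–olefin cyclizations terminated by silyl enol ethers and the gamma-alkylation of silyl dienol ethers by tertiary carbocations; C3 keeps the epoxide configuration, and because C5 must be attacked perpendicular to the diene plane by a chain anchored on the neighbouring C10, the ring fusion should form cis under kinetic control.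

Step 8
Reactants: 12
Product: 13 (4aS,6R,8aS)-6-hydroxy-5,5,8a-trimethyl-4a,5,6,7,8,8a-hexahydronaphthalen-2(1H)-one
Conditions: NaOMe (0.3 equiv), MeOH, 50 °C
Reagents that add atoms: none
Why: Vinylogous epimerization by reversible gamma-deprotonation to the extended enolate should equilibrate C5 to the trans-fused enone, in which ring A is a chair without an axial ring bond and the angular methyl has no syn-axial hydrogens across the sp2 carbons of ring B.

Step 9
Reactants: 13
Product: 16 (4aS,6R,8aR)-6-hydroxy-5,5,8a-trimethyl-1-methylidene-4a,5,6,7,8,8a-hexahydronaphthalen-2(1H)-one, via Mannich base 14 (not isolated), via ammonium iodide 15 (not isolated)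
Conditions: LiN(iPr)2 (2.2 equiv), THF, −78 °C; CH2=NMe2+ I−, −78 °C to rt; then MeI, MeOH, rt; then aq. NaHCO3, CH2Cl2, rt
Reagents that add atoms: dimethyl(methylidene)ammonium iodide C=[N+](C)C.[I-]
Why: Kinetic deprotonation of an enone by a lithium amide occurs at the alpha' carbon (C9), and the enolate is aminomethylated (Mannich reaction); quaternization and base-induced elimination then give the exocyclic enone, which installs C11, the alkoxide at C3 merely consuming the second equivalent of base.

Step 10
Reactants: 16; 17 7-hydroxy-2H-chromen-2-one (umbelliferone)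
Product: 18 7-{[(1R,4aS,6R,8aR)-6-hydroxy-5,5,8a-trimethyl-2-oxo-1,2,4a,5,6,7,8,8a-octahydronaphthalen-1-yl]methoxy}-2H-chromen-2-one
Conditions: K2CO3 (0.2 equiv), DMF, rt
Reagents that add atoms: none
Why: Oxa-Michael addition of the phenoxide to the unhindered exocyclic methylene (the endocyclic beta carbon C6 is shielded by the ring fusion), followed by protonation of the enolate at C9 from the face opposite the axial angular methyl, should place CH2OAr equatorial, which is also the thermodynamic epimer.

Step 11
Reactants: 18
Product: 19 7-{[(1R,4aS,6R,8aR)-6-hydroxy-5,5,8a-trimethyl-2-methylidene-1,2,4a,5,6,7,8,8a-octahydronaphthalen-1-yl]methoxy}-2H-chromen-2-one (target)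
Conditions: Zn, CH2Br2, TiCl4, THF–CH2Cl2, 0 °C to rt
Reagents that add atoms: dibromomethane BrCBr
Why: Lombardo methylenation, whose non-basic gem-dimetallic reagent converts hindered, enolizable ketones into methylene compounds, should do so without epimerizing C9, expelling the beta-aryloxy group or attacking the coumarin lactone and the free alcohol.

**Compound list**

1 | 2,6-dimethylhepta-1,5-diene | C=C(C)CCC=C(C)C | starting material
2 | trichloroacetyl chloride | ClC(=O)C(Cl)(Cl)Cl | starting material
3 | dichloroketene | ClC(Cl)=C=O | intermediate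
4 | (±)-2,2-dichloro-3-methyl-3-(4-methylpent-3-en-1-yl)cyclobutan-1-one (racemic) | O=C1CC(C)(CCC=C(C)C)C1(Cl)Cl | intermediate
5 | 3-methyl-3-(4-methylpent-3-en-1-yl)cyclobutan-1-one | O=C1CC(C)(CCC=C(C)C)C1 | intermediate
6 | ethynyltrimethylsilane | C#C[Si](C)(C)C | starting material
7 | (S)-5-methyl-5-(4-methylpent-3-en-1-yl)-3-(trimethylsilyl)cyclohex-2-en-1-one | CC(C)=CCC[C@]1(C)CC([Si](C)(C)C)=CC(=O)C1 | intermediate
8 | (R)-5-methyl-5-(4-methylpent-3-en-1-yl)cyclohex-2-en-1-one | CC(C)=CCC[C@]1(C)CC=CC(=O)C1 | intermediate
9 | (R)-5-{2-[(R)-3,3-dimethyloxiran-2-yl]ethyl}-5-methylcyclohex-2-en-1-one | CC1(C)O[C@@H]1CC[C@]2(C)CC=CC(=O)C2 | intermediate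
10 | potassium (S)-5-[2-((R)-3,3-dimethyloxiran-2-yl)ethyl]-5-methylcyclohexa-1,3-dien-1-olate | CC1(C)O[C@@H]1CC[C@]2(C)C=CC=C([O-])C2.[K+] | intermediate
11 | tert-butyl({(S)-5-[2-((R)-3,3-dimethyloxiran-2-yl)ethyl]-5-methylcyclohexa-1,3-dien-1-yl}oxy)dimethylsilane | CC1(C)O[C@@H]1CC[C@]2(C)C=CC=C(O[Si](C)(C)C(C)(C)C)C2 | intermediate
12 | (4aR,6R,8aS)-6-hydroxy-5,5,8a-trimethyl-4a,5,6,7,8,8a-hexahydronaphthalen-2(1H)-one (cis-fused) | O=C1C=C[C@H]2C(C)(C)[C@H](O)CC[C@@]2(C)C1 | intermediate
13 | (4aS,6R,8aS)-6-hydroxy-5,5,8a-trimethyl-4a,5,6,7,8,8a-hexahydronaphthalen-2(1H)-one (trans-fused) | O=C1C=C[C@@H]2C(C)(C)[C@H](O)CC[C@@]2(C)C1 | intermediate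
14 | (4aS,6R,8aR)-1-[(dimethylamino)methyl]-6-hydroxy-5,5,8a-trimethyl-4a,5,6,7,8,8a-hexahydronaphthalen-2(1H)-one (C1 epimers) | O=C1C=C[C@@H]2C(C)(C)[C@H](O)CC[C@@]2(C)C1CN(C)C | intermediate
15 | {[(4aS,6R,8aR)-6-hydroxy-5,5,8a-trimethyl-2-oxo-1,2,4a,5,6,7,8,8a-octahydronaphthalen-1-yl]methyl}trimethylammonium iodide (C1 epimers) | O=C1C=C[C@@H]2C(C)(C)[C@H](O)CC[C@@]2(C)C1C[N+](C)(C)C.[I-] | intermediate
16 | (4aS,6R,8aR)-6-hydroxy-5,5,8a-trimethyl-1-methylidene-4a,5,6,7,8,8a-hexahydronaphthalen-2(1H)-one | O=C1C=C[C@@H]2C(C)(C)[C@H](O)CC[C@@]2(C)C1=C | intermediate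
17 | 7-hydroxy-2H-chromen-2-one (umbelliferone) | O=c1ccc2ccc(O)cc2o1 | starting material
18 | 7-{[(1R,4aS,6R,8aR)-6-hydroxy-5,5,8a-trimethyl-2-oxo-1,2,4a,5,6,7,8,8a-octahydronaphthalen-1-yl]methoxy}-2H-chromen-2-one | O=C1C=C[C@@H]2C(C)(C)[C@H](O)CC[C@@]2(C)[C@@H]1COc1ccc2ccc(=O)oc2c1 | intermediate
19 | 7-{[(1R,4aS,6R,8aR)-6-hydroxy-5,5,8a-trimethyl-2-methylidene-1,2,4a,5,6,7,8,8a-octahydronaphthalen-1-yl]methoxy}-2H-chromen-2-one | C=C1C=C[C@@H]2C(C)(C)[C@H](O)CC[C@@]2(C)[C@@H]1COc1ccc2ccc(=O)oc2c1 | target

**Step count and risks**

Total steps: 11. Longest linear sequence: 11 (1 → 19).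

The three steps most likely to fail:

Step 3 (Proposed new method). What may go wrong: poor discrimination between the two enantiotopic C(O)–CH2 bonds, because methyl and the primary alkyl chain on C10 look similar to the ligand, so that ring expansion proceeds but with low enantiomeric purity. The fallback uses known chemistry and sets out from 5. Insertion of 6 with the achiral system Ni(cod)2/PCy3 in toluene at 100 °C, the conditions established for 3,3-disubstituted cyclobutanones, should give 7 together with its enantiomer (R)-5-methyl-5-(4-methylpent-3-en-1-yl)-3-(trimethylsilyl)cyclohex-2-en-1-one F1. Desilylation as in step 4 then gives 8 together with (S)-5-methyl-5-(4-methylpent-3-en-1-yl)cyclohex-2-en-1-one F2. The racemate is resolved by preparative chromatography on a chiral stationary phase, and the route is rejoined at 8.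

Step 7 (Proposed new method). What may go wrong: rearrangement of the Lewis-acid-activated epoxide by hydride shift, or loss of silicon from the dienol ether, before the C4–C5 bond can form. The fallback uses known chemistry (reductive epoxide radical cyclization, then Saegusa oxidation) and sets out from 9. Its dienolate 10 is quenched with AcOH at −78 °C; kinetic alpha-protonation should give the deconjugated ketone (S)-5-{2-[(R)-3,3-dimethyloxiran-2-yl]ethyl}-5-methylcyclohex-3-en-1-one F3. Cp2TiCl (trivalent titanium, made from Cp2TiCl2 and Mn, with collidine hydrochloride, THF, rt) should open the epoxide to the tertiary radical at C4, which adds 6-exo to C5 of the ring alkene. Reduction and protonation of the secondary radical at C6 should give the cis-fused hydroxy ketone (4aR,6R,8aS)-6-hydroxy-5,5,8a-trimethyloctahydronaphthalen-2(1H)-one F4. LiN(iPr)2 (2.2 equiv) and Me3SiCl give the bis-silyl compound trimethyl({(4aR,6R,8aS)-5,5,8a-trimethyl-6-[(trimethylsilyl)oxy]-1,4,4a,5,6,7,8,8a-octahydronaphthalen-2-yl}oxy)silane F5; enolization goes toward C7 because C9 is neopentyl, and only this enol ether can be dehydrogenated. Saegusa oxidation with Pd(OAc)2 in MeCN gives (4aR,6R,8aS)-5,5,8a-trimethyl-6-[(trimethylsilyl)oxy]-4a,5,6,7,8,8a-hexahydronaphthalen-2(1H)-one F6, and dilute aq. HCl returns 12, where the route is rejoined.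

Step 8. What may go wrong: incomplete equilibration, if the cis/trans equilibrium at C5 does not lie far enough on the trans side, or base-induced self-condensation through the alpha' enolate. The fallback sets C5 by hydrogenation instead of by equilibration and sets out from 12. KOtBu (2.2 equiv) in tBuOH–THF gives the dipotassium alkoxide-dienolate of 12 F7, and a cold AcOH quench should give the deconjugated enone (6R,8aS)-6-hydroxy-5,5,8a-trimethyl-3,5,6,7,8,8a-hexahydronaphthalen-2(1H)-one F8. Hydrogenation over Pd/C in EtOAc should deliver hydrogen to the C5=C6 bond from the face opposite the angular methyl and give the trans-fused ketone (4aS,6R,8aS)-6-hydroxy-5,5,8a-trimethyloctahydronaphthalen-2(1H)-one F9. Silylation as above gives trimethyl({(4aS,6R,8aS)-5,5,8a-trimethyl-6-[(trimethylsilyl)oxy]-1,4,4a,5,6,7,8,8a-octahydronaphthalen-2-yl}oxy)silane F10. Saegusa oxidation with Pd(OAc)2 gives (4aS,6R,8aS)-5,5,8a-trimethyl-6-[(trimethylsilyl)oxy]-4a,5,6,7,8,8a-hexahydronaphthalen-2(1H)-one F11, and dilute aq. HCl gives 13, where the route is rejoined.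

**Further compounds**

F1 | step 3 | (R)-5-methyl-5-(4-methylpent-3-en-1-yl)-3-(trimethylsilyl)cyclohex-2-en-1-one | CC(C)=CCC[C@@]1(C)CC([Si](C)(C)C)=CC(=O)C1
F2 | step 3 | (S)-5-methyl-5-(4-methylpent-3-en-1-yl)cyclohex-2-en-1-one | CC(C)=CCC[C@@]1(C)CC=CC(=O)C1
F3 | step 7 | (S)-5-{2-[(R)-3,3-dimethyloxiran-2-yl]ethyl}-5-methylcyclohex-3-en-1-one | CC1(C)O[C@@H]1CC[C@]2(C)C=CCC(=O)C2
F4 | step 7 | (4aR,6R,8aS)-6-hydroxy-5,5,8a-trimethyloctahydronaphthalen-2(1H)-one | O=C1CC[C@H]2C(C)(C)[C@H](O)CC[C@@]2(C)C1
F5 | step 7 | trimethyl({(4aR,6R,8aS)-5,5,8a-trimethyl-6-[(trimethylsilyl)oxy]-1,4,4a,5,6,7,8,8a-octahydronaphthalen-2-yl}oxy)silane | C[Si](C)(C)OC1=CC[C@H]2C(C)(C)[C@H](O[Si](C)(C)C)CC[C@@]2(C)C1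
F6 | step 7 | (4aR,6R,8aS)-5,5,8a-trimethyl-6-[(trimethylsilyl)oxy]-4a,5,6,7,8,8a-hexahydronaphthalen-2(1H)-one | O=C1C=C[C@H]2C(C)(C)[C@H](O[Si](C)(C)C)CC[C@@]2(C)C1
F7 | step 8 | dipotassium alkoxide-dienolate of 12 | [O-]C1=CC=C2C(C)(C)[C@H]([O-])CC[C@@]2(C)C1.[K+].[K+]
F8 | step 8 | (6R,8aS)-6-hydroxy-5,5,8a-trimethyl-3,5,6,7,8,8a-hexahydronaphthalen-2(1H)-one | O=C1CC=C2C(C)(C)[C@H](O)CC[C@@]2(C)C1
F9 | step 8 | (4aS,6R,8aS)-6-hydroxy-5,5,8a-trimethyloctahydronaphthalen-2(1H)-one | O=C1CC[C@@H]2C(C)(C)[C@H](O)CC[C@@]2(C)C1
F10 | step 8 | trimethyl({(4aS,6R,8aS)-5,5,8a-trimethyl-6-[(trimethylsilyl)oxy]-1,4,4a,5,6,7,8,8a-octahydronaphthalen-2-yl}oxy)silane | C[Si](C)(C)OC1=CC[C@@H]2C(C)(C)[C@H](O[Si](C)(C)C)CC[C@@]2(C)C1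
F11 | step 8 | (4aS,6R,8aS)-5,5,8a-trimethyl-6-[(trimethylsilyl)oxy]-4a,5,6,7,8,8a-hexahydronaphthalen-2(1H)-one | O=C1C=C[C@@H]2C(C)(C)[C@H](O[Si](C)(C)C)CC[C@@]2(C)C1
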